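Ring B (central benzene: C1 arylethyl, C2 H, C3 OMe, C4 benzyl, C5 OH, C6 benzyl) is cut at C1–C2 and C5–C6. C2–C5 then map onto a 2-benzylated acetoacetate (C3 OMe from the ketone, C5 OH from the ester), and C1/C6 onto the alkyne carbons of an aryl ynone whose carbonyl is the latent C6 benzylic carbon. One Diels–Alder/aromatisation between a 2-benzyl-1,3-dimethoxy-1-silyloxybutadiene and a 1-aryl-5-arylpent-2-yn-1-one should therefore deliver the complete, regiodefined substitution pattern of ring B as an ortho-hydroxybenzophenone. Both partners carry O-benzyl groups, so one acidic hydrogenation finally reduces the ketone to CH2 and frees both phenols.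

Key step: step 6

Remark: the target is achiral, so the stereocentres that arise in a few intermediates are racemic and are erased on the way. 4-(Benzyloxy)benzoyl chloride is taken as a purchasable acid chloride.

Step 1
Reactants: 1 methyl acetoacetate; 2 4-(benzyloxy)benzyl chloride
Product: 3 methyl 2-[4-(benzyloxy)benzyl]-3-oxobutanoate (racemic)
Conditions: K2CO3, KI (cat.), acetone, reflux (1 in excess, 2 equiv)
Reagents that add atoms: none
Why: Acetoacetic ester C-alkylation (iodide-assisted SN2 of the β-keto ester enolate on an activated benzylic chloride) should give the mono-benzylated ester, excess 1 limiting dialkylation, and the new C2 centre is formed racemic and is planarised in step 2.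

Step 2
Reactants: 3 methyl 2-[4-(benzyloxy)benzyl]-3-oxobutanoate
Product: 5 methyl 2-[4-(benzyloxy)benzyl]-3-methoxybut-2-enoate (E/Z mixture), via dimethyl ketal 4 (not isolated)
Conditions: HC(OMe)3, MeOH, H2SO4 (cat.), rt; then TsOH (cat.), toluene, 110 °C, MeOH distilled off
Reagents that add atoms: trimethyl orthoformate, COC(OC)OC
Why: Acid-catalysed ketalisation with the orthoformate as water scavenger, then acid-catalysed elimination of methanol into conjugation with the ester (enol ether formation), should give the β-methoxy enoate, and the E/Z mixture is acceptable because this double bond becomes a single bond in the dienolate of step 3.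

Step 3
Reactants: 5 methyl 2-[4-(benzyloxy)benzyl]-3-methoxybut-2-enoate
Product: 7 2-[4-(benzyloxy)benzyl]-1,3-dimethoxy-1-(trimethylsilyloxy)buta-1,3-diene (ketene acetal geometry undefined), via lithium dienolate 6 (not isolated)
Conditions: LiN(iPr)2 (LDA, commercial solution), THF, −78 °C; TMSCl, −78 °C → rt; pentane, filtration under argon, used crude
Reagents that add atoms: chlorotrimethylsilane, C[Si](C)(C)Cl
Why: Kinetic γ-deprotonation of the vinylogous ester gives the extended lithium dienolate, which the hard electrophile TMSCl traps on oxygen (silyl ketene acetal formation, the standard preparation of 1,3-dialkoxy-1-silyloxydienes), and the benzyl ether and the benzylic CH2 are inert to the amide base at −78 °C.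

Step 4
Reactants: 8 3-methoxybenzyl bromide
Product: 10 4-(3-methoxyphenyl)but-1-yne, via C-silyl alkyne 9 (not isolated)
Conditions: 1-(trimethylsilyl)propyne, n-BuLi, THF, −78 °C; then 8, −78 °C → rt; then MeOH, K2CO3 (cat.), rt
Reagents that add atoms: 1-(trimethylsilyl)propyne, CC#C[Si](C)(C)C
Why: Propargylic lithiation of the silylpropyne and SN2 alkylation by the benzylic bromide, with the silyl group steering attack to the propargylic rather than the allenic terminus, followed by base-catalysed methanolysis of the alkynyl C–Si bond (protodesilylation), should give the terminal alkyne.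

Step 5
Reactants: 10 4-(3-methoxyphenyl)but-1-yne; 11 4-(benzyloxy)benzoyl chloride
Product: 12 1-[4-(benzyloxy)phenyl]-5-(3-methoxyphenyl)pent-2-yn-1-one
Conditions: PdCl2(PPh3)2 (2 mol %), CuI (4 mol %), Et3N, THF, rt
Reagents that add atoms: none
Why: Acyl Sonogashira coupling (oxidative addition of the aroyl chloride to zerovalent palladium, transmetalation from the copper acetylide, reductive elimination) should give the ynone directly at the ketone oxidation level without over-addition, the ethers being spectators.

Step 6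
Reactants: 7 2-[4-(benzyloxy)benzyl]-1,3-dimethoxy-1-(trimethylsilyloxy)buta-1,3-diene; 12 1-[4-(benzyloxy)phenyl]-5-(3-methoxyphenyl)pent-2-yn-1-one
Product: 15 [4-(benzyloxy)phenyl]{3-[4-(benzyloxy)benzyl]-2-hydroxy-4-methoxy-6-[2-(3-methoxyphenyl)ethyl]phenyl}methanone, via cyclohexadiene ketal cycloadduct 13 (not isolated), via aryl trimethylsilyl ether 14 (not isolated)
Conditions: 7 (2.5 equiv), toluene, 110 °C, sealed tube; then 1 M HCl, THF, rt
Reagents that add atoms: none
Why: The electron-rich diene 7 and the electron-poor ynone 12 should combine in a strongly asynchronous normal-demand Diels–Alder reaction in which bonding of the unsubstituted CH2 terminus of 7 to the β-alkyne carbon (future C2–C1) runs ahead of bonding of the ketene acetal carbon to the α-carbon (future C5–C6), giving ketal 13. The closest known reaction type is the cycloaddition of 1,3-dioxygenated 1-silyloxydienes (Brassard type) with acetylenic ketones and esters followed by aromatisation to resorcinol monoethers. Ring B closes as the six-membered ring of a suprafacial [4+2] addition or, at the stepwise limit (Mukaiyama–Michael addition first), by a favoured 6-exo-trig attack of the allenolate α-carbon on the ester-derived oxocarbenium carbon, and both paths give the same ring. On acidic work-up the more basic methoxy oxygen of the mixed ketal leaves (or the O–Si bond is hydrolysed first and the hemiketal collapses), so that 13 aromatises through silyl ether 14 to the hydrogen-bonded phenol 15 with C5 as OH and C3 keeping the methoxy group of the diene. The single sp3 ketal centre of 13 is racemic and disappears on aromatisation, so no stereocontrol is required. The step needs regioselectivity and conjugate rather than carbonyl attack: the largest HOMO coefficient of 7 lies on its CH2 terminus (pushed by the 3-OMe and the ketene acetal), the largest LUMO coefficient of 12 on the β-carbon, no Lewis acid is present to activate the carbonyl, and the linear alkyne keeps steric demand low next to the 2-benzyl group.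

Step 7
Reactants: 15 [4-(benzyloxy)phenyl]{3-[4-(benzyloxy)benzyl]-2-hydroxy-4-methoxy-6-[2-(3-methoxyphenyl)ethyl]phenyl}methanone
Product: 18 2,6-bis(4-hydroxybenzyl)-3-methoxy-5-[2-(3-methoxyphenyl)ethyl]phenol, via debenzylated ketone 16 (not isolated), via debenzylated diarylmethanol 17 (not isolated)
Conditions: H2 (4 bar), 10% Pd/C, AcOH–EtOAc 1:1, 45 °C
Reagents that add atoms: none
Why: Heterogeneous palladium-catalysed hydrogenolysis should first cleave the two O-benzyl bonds and then hydrogenate the diaryl ketone to the doubly benzylic carbinol, which in acetic acid is reduced to the methylene directly or through an ortho- or para-quinone methide, while aryl methyl ethers and the arenes are untouched and no stereocentre remains.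

Compound list
1 | methyl acetoacetate | COC(=O)CC(C)=O | starting material
2 | 4-(benzyloxy)benzyl chloride | ClCc1ccc(OCc2ccccc2)cc1 | starting material
3 | methyl 2-[4-(benzyloxy)benzyl]-3-oxobutanoate (racemic) | COC(=O)C(Cc1ccc(OCc2ccccc2)cc1)C(C)=O | intermediate
4 | methyl 2-[4-(benzyloxy)benzyl]-3,3-dimethoxybutanoate (racemic dimethyl ketal) | COC(=O)C(Cc1ccc(OCc2ccccc2)cc1)C(C)(OC)OC | intermediate (not isolated)
5 | methyl 2-[4-(benzyloxy)benzyl]-3-methoxybut-2-enoate (E/Z mixture) | COC(=O)C(Cc1ccc(OCc2ccccc2)cc1)=C(C)OC | intermediate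
6 | lithium 2-[4-(benzyloxy)benzyl]-1,3-dimethoxybuta-1,3-dien-1-olate | C=C(OC)C(Cc1ccc(OCc2ccccc2)cc1)=C(OC)O[Li] | intermediate (not isolated)
7 | 2-[4-(benzyloxy)benzyl]-1,3-dimethoxy-1-(trimethylsilyloxy)buta-1,3-diene (ketene acetal geometry undefined) | C=C(OC)C(Cc1ccc(OCc2ccccc2)cc1)=C(OC)O[Si](C)(C)C | intermediate
8 | 3-methoxybenzyl bromide | COc1cccc(CBr)c1 | starting material
9 | trimethyl[4-(3-methoxyphenyl)but-1-yn-1-yl]silane | COc1cccc(CCC#C[Si](C)(C)C)c1 | intermediate (not isolated)
10 | 4-(3-methoxyphenyl)but-1-yne | C#CCCc1cccc(OC)c1 | intermediate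
11 | 4-(benzyloxy)benzoyl chloride | O=C(Cl)c1ccc(OCc2ccccc2)cc1 | starting material
12 | 1-[4-(benzyloxy)phenyl]-5-(3-methoxyphenyl)pent-2-yn-1-one | O=C(C#CCCc1cccc(OC)c1)c1ccc(OCc2ccccc2)cc1 | intermediate
13 | [4-(benzyloxy)phenyl]{5-[4-(benzyloxy)benzyl]-4,6-dimethoxy-2-[2-(3-methoxyphenyl)ethyl]-6-(trimethylsilyloxy)cyclohexa-1,4-dien-1-yl}methanone (racemic) | COC1=C(Cc2ccc(OCc3ccccc3)cc2)C(OC)(O[Si](C)(C)C)C(C(=O)c2ccc(OCc3ccccc3)cc2)=C(CCc2cccc(OC)c2)C1 | intermediate (not isolated)
14 | [4-(benzyloxy)phenyl]{3-[4-(benzyloxy)benzyl]-4-methoxy-6-[2-(3-methoxyphenyl)ethyl]-2-(trimethylsilyloxy)phenyl}methanone | COc1cccc(CCc2cc(OC)c(Cc3ccc(OCc4ccccc4)cc3)c(O[Si](C)(C)C)c2C(=O)c2ccc(OCc3ccccc3)cc2)c1 | intermediate (not isolated)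
15 | [4-(benzyloxy)phenyl]{3-[4-(benzyloxy)benzyl]-2-hydroxy-4-methoxy-6-[2-(3-methoxyphenyl)ethyl]phenyl}methanone | COc1cccc(CCc2cc(OC)c(Cc3ccc(OCc4ccccc4)cc3)c(O)c2C(=O)c2ccc(OCc3ccccc3)cc2)c1 | intermediate
16 | (4-hydroxyphenyl){2-hydroxy-3-(4-hydroxybenzyl)-4-methoxy-6-[2-(3-methoxyphenyl)ethyl]phenyl}methanone | COc1cccc(CCc2cc(OC)c(Cc3ccc(O)cc3)c(O)c2C(=O)c2ccc(O)cc2)c1 | intermediate (not isolated)
17 | 2-[hydroxy(4-hydroxyphenyl)methyl]-6-(4-hydroxybenzyl)-5-methoxy-3-[2-(3-methoxyphenyl)ethyl]phenol (racemic) | COc1cccc(CCc2cc(OC)c(Cc3ccc(O)cc3)c(O)c2C(O)c2ccc(O)cc2)c1 | intermediate (not isolated)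
18 | 2,6-bis(4-hydroxybenzyl)-3-methoxy-5-[2-(3-methoxyphenyl)ethyl]phenol | COc1cccc(CCc2cc(OC)c(Cc3ccc(O)cc3)c(O)c2Cc2ccc(O)cc2)c1 | target

Total step count: 7. Longest linear sequence: 5 steps (steps 1, 2, 3, 6, 7); the ynone branch (steps 4, 5) joins at step 6.

Steps most likely to fail

Step 6. The cycloaddition between the 2-benzyl diene and the β-alkyl aryl ynone may be too slow at temperatures that the silyl ketene acetal survives, so that desilylation and oligomerisation of the diene outrun ring formation. The fallback sets out from 10 (with 7) and comes back to the route at 18. Alkyne 10 is formylated (n-BuLi, THF, −78 °C; DMF; buffered quench) to 5-(3-methoxyphenyl)pent-2-ynal F1, a more electrophilic and sterically smaller dienophile. Its Diels–Alder reaction with 7 (toluene, rt to 60 °C; then dilute HCl) should give, with the same regiochemistry, 3-[4-(benzyloxy)benzyl]-2-hydroxy-4-methoxy-6-[2-(3-methoxyphenyl)ethyl]benzaldehyde F2. Addition of 4-(benzyloxy)phenylmagnesium bromide (2.5 equiv, THF, 0 °C) then gives racemic [4-(benzyloxy)phenyl]{3-[4-(benzyloxy)benzyl]-2-hydroxy-4-methoxy-6-[2-(3-methoxyphenyl)ethyl]phenyl}methanol F3. Under the conditions of step 7 this carbinol should lose the benzylic hydroxyl and both benzyl groups to give 18.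

Step 7. Hydrogenation may stall at the hindered, hydrogen-bonded ketone or at the carbinol, or the acid may promote Friedel–Crafts capture of the diarylmethyl cation by the tethered methoxyphenyl ring. The fallback sets out from 15 and comes back at 18. Acylation of the phenol with ClCO2Et/Et3N (THF, 0 °C) gives 2-[4-(benzyloxy)benzoyl]-6-[4-(benzyloxy)benzyl]-5-methoxy-3-[2-(3-methoxyphenyl)ethyl]phenyl ethyl carbonate F4. NaBH4 in THF–H2O reduces the now unchelated ketone; the alkoxide takes over the carbonate and eliminates to an ortho-quinone methide that is reduced in the same flask. This should give 2,6-bis[4-(benzyloxy)benzyl]-3-methoxy-5-[2-(3-methoxyphenyl)ethyl]phenol F5 under basic, cation-free conditions. Neutral hydrogenolysis (H2, 10% Pd/C, EtOAc–MeOH, rt) then removes the two benzyl groups to give 18.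

Step 2. Ketalisation of the α-branched ketone may stall, or methanol may not be eliminated cleanly, leaving a ketone/ketal/enol ether mixture that cannot be distilled. The fallback sets out from 3 and comes back at 15, and it avoids the methyl enol ether altogether. Ketoester 3 is O-silylated (TMSCl, Et3N, rt) to methyl 2-[4-(benzyloxy)benzyl]-3-(trimethylsilyloxy)but-2-enoate F6. LiN(iPr)2/TMSCl (THF, −78 °C) converts this into 2-[4-(benzyloxy)benzyl]-1-methoxy-1,3-bis(trimethylsilyloxy)buta-1,3-diene F7. Cycloaddition with 12 as in step 6 and acidic work-up should give the resorcinol [4-(benzyloxy)phenyl]{3-[4-(benzyloxy)benzyl]-2,4-dihydroxy-6-[2-(3-methoxyphenyl)ethyl]phenyl}methanone F8. Methylation with MeI/K2CO3 (1.1 equiv, acetone, rt) should go to the free 4-OH, because the 2-OH is locked in the hydrogen bond to the ketone, and gives 15.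

Further compounds
F1 | step 6 | 5-(3-methoxyphenyl)pent-2-ynal | O=CC#CCCc1cccc(OC)c1
F2 | step 6 | 3-[4-(benzyloxy)benzyl]-2-hydroxy-4-methoxy-6-[2-(3-methoxyphenyl)ethyl]benzaldehyde | COc1cccc(CCc2cc(OC)c(Cc3ccc(OCc4ccccc4)cc3)c(O)c2C=O)c1
F3 | step 6 | [4-(benzyloxy)phenyl]{3-[4-(benzyloxy)benzyl]-2-hydroxy-4-methoxy-6-[2-(3-methoxyphenyl)ethyl]phenyl}methanol (racemic) | COc1cccc(CCc2cc(OC)c(Cc3ccc(OCc4ccccc4)cc3)c(O)c2C(O)c2ccc(OCc3ccccc3)cc2)c1
F4 | step 7 | 2-[4-(benzyloxy)benzoyl]-6-[4-(benzyloxy)benzyl]-5-methoxy-3-[2-(3-methoxyphenyl)ethyl]phenyl ethyl carbonate | CCOC(=O)Oc1c(Cc2ccc(OCc3ccccc3)cc2)c(OC)cc(CCc2cccc(OC)c2)c1C(=O)c1ccc(OCc2ccccc2)cc1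
F5 | step 7 | 2,6-bis[4-(benzyloxy)benzyl]-3-methoxy-5-[2-(3-methoxyphenyl)ethyl]phenol | COc1cccc(CCc2cc(OC)c(Cc3ccc(OCc4ccccc4)cc3)c(O)c2Cc2ccc(OCc3ccccc3)cc2)c1
F6 | step 2 | methyl 2-[4-(benzyloxy)benzyl]-3-(trimethylsilyloxy)but-2-enoate | COC(=O)C(Cc1ccc(OCc2ccccc2)cc1)=C(C)O[Si](C)(C)C
F7 | step 2 | 2-[4-(benzyloxy)benzyl]-1-methoxy-1,3-bis(trimethylsilyloxy)buta-1,3-diene | C=C(O[Si](C)(C)C)C(Cc1ccc(OCc2ccccc2)cc1)=C(OC)O[Si](C)(C)C
F8 | step 2 | [4-(benzyloxy)phenyl]{3-[4-(benzyloxy)benzyl]-2,4-dihydroxy-6-[2-(3-methoxyphenyl)ethyl]phenyl}methanone | COc1cccc(CCc2cc(O)c(Cc3ccc(OCc4ccccc4)cc3)c(O)c2C(=O)c2ccc(OCc3ccccc3)cc2)c1
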